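**Plan**

- Ring A is numbered as in the target: C1 side chain, C2 OH, C3 3-hydroxybenzoyl, C4 OH, C5 prenyl, C6 OMe. Oxygen on C2, C4 and C6 alternates with carbon on C1, C3 and C5, so ring A is an acylphloroglucinol, the aromatised form of a 7-aryl-3,5,7-trioxoheptanoate with alkyl groups on chain C2 and C4. This alternation is what permits a Claisen ring closure.
- Retrosynthesis: remove the ring B allyl ether and the C6 O-methyl group, then open ring A at C2–C3. The open chain is cut at C1–C2 (CO2), at C3–C(=O)Ar (aroylation), at C1–CH2 of the side chain (alkylation) and at C5–prenyl, which leads back to acetylacetone.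
- Forward: acetylacetone is prenylated at its central carbon, alkylated at one methyl group through the dianion, aroylated at the other methyl group, then carboxylated through the trianion and esterified. Ring A, the only ring made (ring B is bought), is then closed, methylated at the C6 oxygen and deallylated.
- Stereochemistry: the single stereocentre is C4 of (R)-limonene. Ring cleavage, oxidation, methylenation and decarboxylative iodination all act on other carbons, and the centre carries no acidic hydrogen in any later step.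

Key step: step 10

Assumption: compounds 10, 11 and 14–17 are keto–enol and epimer mixtures at the carbons flanked by carbonyl groups; these centres are drawn without configuration and all vanish when ring A becomes aromatic.

**Route**

Step 1
Reactants: 1 (R)-limonene
Product: 3 (3R)-6-oxo-3-(prop-1-en-2-yl)heptanal, via ozonide 2 (not isolated)
Conditions: O3 (1.0 equiv), CH2Cl2, −78 °C; then PPh3, −78 °C → rt
Reagents that add atoms: ozone, [O-][O+]=O
Why: Ozonolysis with reductive work-up; the trisubstituted ring alkene is more electron-rich than the 1,1-disubstituted isopropenyl group, so one equivalent of ozone should cleave it selectively, and the stereocentre is not involved.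

Step 2
Reactants: 3 (3R)-6-oxo-3-(prop-1-en-2-yl)heptanal
Product: 4 (3R)-6-oxo-3-(prop-1-en-2-yl)heptanoic acid
Conditions: NaClO2, NaH2PO4, 2-methylbut-2-ene, t-BuOH/H2O, 0 °C → rt (crude 3 used at once)
Reagents that add atoms: sodium chlorite, [Na+].[O-]Cl=O
Why: Pinnick oxidation converts the aldehyde only, the scavenger alkene takes up HOCl before it can reach the isopropenyl group, and the stereocentre is β to the carbonyl and cannot epimerise.

Step 3
Reactants: 4 (3R)-6-oxo-3-(prop-1-en-2-yl)heptanoic acid
Product: 5 (3R)-6-methyl-3-(prop-1-en-2-yl)hept-6-enoic acid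
Conditions: Ph3PCH3Br (2.5 equiv), KOt-Bu (3.5 equiv), THF, 0 °C → rt; then cold 1 M HCl
Reagents that add atoms: methyltriphenylphosphonium bromide, C[P+](c1ccccc1)(c1ccccc1)c1ccccc1.[Br-]
Why: Wittig methylenation of the methyl ketone; the acid is present as its potassium carboxylate, which is inert to the ylide.

Step 4
Reactants: 5 (3R)-6-methyl-3-(prop-1-en-2-yl)hept-6-enoic acid
Product: 7 (3S)-3-(iodomethyl)-2,6-dimethylhepta-1,6-diene, via Barton ester 6 (not isolated)
Conditions: N-hydroxypyridine-2-thione, DCC, DMAP (cat.), PhH, rt, dark; then CHI3 (2 equiv), hν (tungsten lamp), rt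
Reagents that add atoms: iodoform, IC(I)I; N-hydroxypyridine-2-thione, On1ccccc1=S (atoms remain in 6 only)
Why: Barton decarboxylative iodination; the thiohydroxamate ester fragments under light to CO2 and a primary radical that should abstract iodine from CHI3 before it can cyclise or rearrange, and the stereocentre is β to the radical and untouched (the descriptor changes to S only through the priority rules).

Step 5
Reactants: 8 acetylacetone, 9 prenyl bromide
Product: 10 3-(3-methylbut-2-en-1-yl)pentane-2,4-dione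
Conditions: 8 (1.5 equiv), K2CO3, acetone, reflux
Reagents that add atoms: none
Why: C-alkylation of a β-diketone enolate by an allylic bromide (SN2); excess diketone should hold the reaction at the mono-alkyl stage.

Step 6
Reactants: 10 3-(3-methylbut-2-en-1-yl)pentane-2,4-dione, 7 (3S)-3-(iodomethyl)-2,6-dimethylhepta-1,6-diene
Product: 11 (7R)-10-methyl-3-(3-methylbut-2-en-1-yl)-7-(prop-1-en-2-yl)undec-10-ene-2,4-dione
Conditions: 10 (1.5 equiv), LiN(i-Pr)2 (3.1 equiv), THF, −78 → 0 °C; then 7, THF/DMPU, 0 °C → rt; cold 1 M HCl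
Reagents that add atoms: none
Why: Hauser-type dianion alkylation; the second deprotonation takes place at a terminal methyl group, and this more basic carbanion displaces the primary iodide (SN2) at a carbon next to, not at, the stereocentre.

Step 7
Reactants: 12 methyl 3-hydroxybenzoate
Product: 13 methyl 3-(prop-2-en-1-yloxy)benzoate
Conditions: allyl bromide, K2CO3, acetone, reflux
Reagents that add atoms: allyl bromide, C=CCBr
Why: Williamson ether synthesis on a phenol; the allyl ether withstands the amide bases and methoxide used later and can be removed without acid.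

Step 8
Reactants: 11 (7R)-10-methyl-3-(3-methylbut-2-en-1-yl)-7-(prop-1-en-2-yl)undec-10-ene-2,4-dione, 13 methyl 3-(prop-2-en-1-yloxy)benzoate
Product: 14 (8R)-11-methyl-4-(3-methylbut-2-en-1-yl)-8-(prop-1-en-2-yl)-1-[3-(prop-2-en-1-yloxy)phenyl]dodec-11-ene-1,3,5-trione
Conditions: LiN(i-Pr)2 (3.2 equiv), THF, −78 → 0 °C; then 13 (1.0 equiv), −78 °C → rt; cold 1 M HCl
Reagents that add atoms: none
Why: Claisen condensation of a β-diketone dianion with a non-enolisable aryl ester; kinetic deprotonation should take the remaining methyl group in preference to the C5 methylene, and the third equivalent of base absorbs the more acidic triketone product.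

Step 9
Reactants: 14 (8R)-11-methyl-4-(3-methylbut-2-en-1-yl)-8-(prop-1-en-2-yl)-1-[3-(prop-2-en-1-yloxy)phenyl]dodec-11-ene-1,3,5-trione
Product: 16 methyl 7-[3-(prop-2-en-1-yloxy)phenyl]-2-[(2R)-5-methyl-2-(prop-1-en-2-yl)hex-5-en-1-yl]-4-(3-methylbut-2-en-1-yl)-3,5,7-trioxoheptanoate, via triketo acid 15 (not isolated)
Conditions: LiN(i-Pr)2 (3.5 equiv), THF, −78 → 0 °C; CO2 (g), −78 °C; cold 1 M HCl/Et2O; then Me3SiCHN2 (1.05 equiv), PhMe/MeOH, 0 °C
Reagents that add atoms: carbon dioxide, O=C=O; (trimethylsilyl)diazomethane, C[Si](C)(C)C=[N+]=[N-]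
Why: Polyanion carboxylation; the third deprotonation can occur only at the C6 methylene, the one site activated by a single carbonyl, this most basic carbon of the trianion takes up CO2, and the α-branched β-keto acid is esterified cold before it can decarboxylate.

Step 10
Reactants: 16 methyl 7-[3-(prop-2-en-1-yloxy)phenyl]-2-[(2R)-5-methyl-2-(prop-1-en-2-yl)hex-5-en-1-yl]-4-(3-methylbut-2-en-1-yl)-3,5,7-trioxoheptanoate
Product: 18 {2,4,6-trihydroxy-3-[(2R)-5-methyl-2-(prop-1-en-2-yl)hex-5-en-1-yl]-5-(3-methylbut-2-en-1-yl)phenyl}[3-(prop-2-en-1-yloxy)phenyl]methanone, via cyclohexanetrione 17 (not isolated)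
Conditions: Mg(OMe)2 (8 equiv), degassed MeOH, Ar, rt → 50 °C; then cold 1 M HCl
Reagents that add atoms: none
Why: Mg(OMe)2 turns the triketo ester into a chelated magnesium polyenolate in which chain C6, flanked by the C5 and C7 ketones, lies next to the C1 ester carbonyl; C6 adds to C1, methoxide leaves, and the 2-aroylcyclohexane-1,3,5-trione 17 enolises irreversibly to the phloroglucinol. This is the Claisen (Dieckmann-type) cyclisation established for 7-aryl-3,5,7-trioxoheptanoates with Mg(OMe)2, and it makes the ring A bond C2–C3 of the target. Ring A closes in the 6-(enolexo)-exo-trig mode. No stereocentre is created: the epimeric chain C2 and C4 centres become sp2 on aromatisation, and the side-chain centre has no acidic hydrogen and is untouched. The step needs C-acylation at C1 in preference to the aldol fold (C2 onto C7) and to pyranone closure through an enol oxygen; the alkyl group on chain C2 makes the aldol adduct quaternary there, so it cannot dehydrate to an arene and reverts, while magnesium chelation ties up the enol oxygens and leaves carbon as the nucleophile.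

Step 11
Reactants: 18 {2,4,6-trihydroxy-3-[(2R)-5-methyl-2-(prop-1-en-2-yl)hex-5-en-1-yl]-5-(3-methylbut-2-en-1-yl)phenyl}[3-(prop-2-en-1-yloxy)phenyl]methanone
Product: 19 {2,6-dihydroxy-4-methoxy-3-[(2R)-5-methyl-2-(prop-1-en-2-yl)hex-5-en-1-yl]-5-(3-methylbut-2-en-1-yl)phenyl}[3-(prop-2-en-1-yloxy)phenyl]methanone
Conditions: Me2SO4 (1.05 equiv), K2CO3 (1.1 equiv), acetone, rt
Reagents that add atoms: dimethyl sulfate, COS(=O)(=O)OC
Why: Williamson-type O-methylation under weak base; the hydroxyl para to the ketone (C6 of ring A) is the most acidic and is not hydrogen-bonded to the carbonyl, so its phenoxide should react first while the two ortho hydroxyls are held back by chelation.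

Step 12
Reactants: 19 {2,6-dihydroxy-4-methoxy-3-[(2R)-5-methyl-2-(prop-1-en-2-yl)hex-5-en-1-yl]-5-(3-methylbut-2-en-1-yl)phenyl}[3-(prop-2-en-1-yloxy)phenyl]methanone
Product: 20 CNP0139402.2, {2,6-dihydroxy-4-methoxy-3-[(2R)-5-methyl-2-(prop-1-en-2-yl)hex-5-en-1-yl]-5-(3-methylbut-2-en-1-yl)phenyl}(3-hydroxyphenyl)methanone
Conditions: Pd(PPh3)4 (5 mol %), morpholine (10 equiv), THF, rt
Reagents that add atoms: none
Why: Tsuji–Trost deallylation; zerovalent palladium ionises the aryl allyl ether to a π-allyl complex that morpholine captures, under neutral conditions that leave the prenyl, isopropenyl and methallyl alkenes and the free phenols alone.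

**Compound list**

1 | (R)-limonene, (4R)-1-methyl-4-(prop-1-en-2-yl)cyclohex-1-ene | CC1=CC[C@@H](CC1)C(C)=C | starting material
2 | limonene ring ozonide, (4R)-1-methyl-4-(prop-1-en-2-yl)-7,8,9-trioxabicyclo[4.2.1]nonane (bridgehead carbons unassigned) | CC12CC[C@H](CC(OO1)O2)C(C)=C | intermediate (not isolated)
3 | (3R)-6-oxo-3-(prop-1-en-2-yl)heptanal | CC(=O)CC[C@H](CC=O)C(C)=C | intermediate
4 | (3R)-6-oxo-3-(prop-1-en-2-yl)heptanoic acid | CC(=O)CC[C@H](CC(=O)O)C(C)=C | intermediate
5 | (3R)-6-methyl-3-(prop-1-en-2-yl)hept-6-enoic acid | C=C(C)CC[C@H](CC(=O)O)C(C)=C | intermediate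
6 | 2-thioxopyridin-1(2H)-yl (3R)-6-methyl-3-(prop-1-en-2-yl)hept-6-enoate (Barton ester) | C=C(C)CC[C@H](CC(=O)On1ccccc1=S)C(C)=C | intermediate (not isolated)
7 | (3S)-3-(iodomethyl)-2,6-dimethylhepta-1,6-diene | C=C(C)CC[C@H](CI)C(C)=C | intermediate
8 | acetylacetone (pentane-2,4-dione) | CC(=O)CC(C)=O | starting material
9 | prenyl bromide (1-bromo-3-methylbut-2-ene) | CC(C)=CCBr | starting material
10 | 3-(3-methylbut-2-en-1-yl)pentane-2,4-dione | CC(=O)C(CC=C(C)C)C(C)=O | intermediate
11 | (7R)-10-methyl-3-(3-methylbut-2-en-1-yl)-7-(prop-1-en-2-yl)undec-10-ene-2,4-dione | C=C(C)CC[C@H](CCC(=O)C(CC=C(C)C)C(C)=O)C(C)=C | intermediate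
12 | methyl 3-hydroxybenzoate | COC(=O)c1cccc(O)c1 | starting material
13 | methyl 3-(prop-2-en-1-yloxy)benzoate | COC(=O)c1cccc(OCC=C)c1 | intermediate
14 | (8R)-11-methyl-4-(3-methylbut-2-en-1-yl)-8-(prop-1-en-2-yl)-1-[3-(prop-2-en-1-yloxy)phenyl]dodec-11-ene-1,3,5-trione | C=C(C)CC[C@H](CCC(=O)C(CC=C(C)C)C(=O)CC(=O)c1cccc(OCC=C)c1)C(C)=C | intermediate
15 | 7-[3-(prop-2-en-1-yloxy)phenyl]-2-[(2R)-5-methyl-2-(prop-1-en-2-yl)hex-5-en-1-yl]-4-(3-methylbut-2-en-1-yl)-3,5,7-trioxoheptanoic acid | C=C(C)CC[C@H](CC(C(=O)O)C(=O)C(CC=C(C)C)C(=O)CC(=O)c1cccc(OCC=C)c1)C(C)=C | intermediate (not isolated)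
16 | methyl 7-[3-(prop-2-en-1-yloxy)phenyl]-2-[(2R)-5-methyl-2-(prop-1-en-2-yl)hex-5-en-1-yl]-4-(3-methylbut-2-en-1-yl)-3,5,7-trioxoheptanoate | C=C(C)CC[C@H](CC(C(=O)OC)C(=O)C(CC=C(C)C)C(=O)CC(=O)c1cccc(OCC=C)c1)C(C)=C | intermediate
17 | 2-[3-(prop-2-en-1-yloxy)benzoyl]-4-[(2R)-5-methyl-2-(prop-1-en-2-yl)hex-5-en-1-yl]-6-(3-methylbut-2-en-1-yl)cyclohexane-1,3,5-trione | C=C(C)CC[C@H](CC1C(=O)C(C(=O)c2cccc(OCC=C)c2)C(=O)C(CC=C(C)C)C1=O)C(C)=C | intermediate (not isolated)
18 | {2,4,6-trihydroxy-3-[(2R)-5-methyl-2-(prop-1-en-2-yl)hex-5-en-1-yl]-5-(3-methylbut-2-en-1-yl)phenyl}[3-(prop-2-en-1-yloxy)phenyl]methanone | C=C(C)CC[C@H](Cc1c(O)c(C(=O)c2cccc(OCC=C)c2)c(O)c(CC=C(C)C)c1O)C(=C)C | intermediate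
19 | {2,6-dihydroxy-4-methoxy-3-[(2R)-5-methyl-2-(prop-1-en-2-yl)hex-5-en-1-yl]-5-(3-methylbut-2-en-1-yl)phenyl}[3-(prop-2-en-1-yloxy)phenyl]methanone | C=C(C)CC[C@H](Cc1c(O)c(C(=O)c2cccc(OCC=C)c2)c(O)c(CC=C(C)C)c1OC)C(=C)C | intermediate
20 | CNP0139402.2, {2,6-dihydroxy-4-methoxy-3-[(2R)-5-methyl-2-(prop-1-en-2-yl)hex-5-en-1-yl]-5-(3-methylbut-2-en-1-yl)phenyl}(3-hydroxyphenyl)methanone | C=C(C)CC[C@H](Cc1c(O)c(C(=O)c2cccc(O)c2)c(O)c(CC=C(C)C)c1OC)C(=C)C | target

**Count**

Total steps: 12. Longest linear sequence: 10 steps (steps 1–4, 6, 8–12, from 1).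

**Steps most likely to fail**

Step 10: the ester carbonyl is α-branched, so carbon–carbon closure may be slow enough for methoxide to cleave the polyketone chain (retro-Claisen) or for an enol oxygen to acylate instead. The fallback changes the acyl donor and removes the alkoxide. It sets out from triketo acid 15, which is treated cold with 1,1'-carbonyldiimidazole in THF to give the acyl imidazolide F1. MgCl2 and Et3N then generate the magnesium enolate of the C5/C7 diketone, which is C-acylated by the imidazolide within the same molecule (acylation of a magnesium enolate by an acyl imidazole, Masamune type). The same ring A bond forms and the route is rejoined at 18.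

Step 9: the third deprotonation at the substituted C6 methylene may be incomplete, or the α-branched β-keto acid may lose CO2 before it is esterified. The fallback puts the ester carbon on a methyl group first. It sets out from 10, whose dianion (LiN(i-Pr)2) is acylated at a methyl group with dimethyl carbonate to give methyl 4-(3-methylbut-2-en-1-yl)-3,5-dioxohexanoate F2. The dianion of F2 (C2 and C4 deprotonated) is alkylated by iodide 7 at C2, the less stabilised site and the only unhindered one once C4 is prenylated, to give the C2-alkylated dioxo ester F3. The trianion of F3 is then aroylated at its C6 methyl group with ester 13 (polyanion chemistry of 3,5-dioxo esters), and the route is rejoined at 16.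

Step 6: the β-hydrogen of iodide 7 is allylic, so elimination of HI by the basic dianion may outrun substitution. The fallback keeps all ten limonene carbons, adds one, and joins the chain by acylation instead of alkylation, which also bypasses the radical step 4. It sets out from acid 5, which (COCl)2 converts into the acid chloride F4 and CH2N2 into the diazoketone F5. Wolff rearrangement (PhCO2Ag, Et3N) in the presence of MeNHOMe gives the one-carbon-longer Weinreb amide F6 (Arndt–Eistert homologation). Separately, the kinetic lithium enolate of commercial 6-methylhept-5-en-2-one (CC(=O)CCC=C(C)C) is condensed with ester 13 to give the aryl diketone F7. The dianion of F7 is acylated at its C4 methylene by F6, and the route is rejoined at 14.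

**Further compounds**

F1 | step 10 | 1-{7-[3-(prop-2-en-1-yloxy)phenyl]-2-[(2R)-5-methyl-2-(prop-1-en-2-yl)hex-5-en-1-yl]-4-(3-methylbut-2-en-1-yl)-3,5,7-trioxoheptanoyl}-1H-imidazole | C=C(C)CC[C@H](CC(C(=O)n1ccnc1)C(=O)C(CC=C(C)C)C(=O)CC(=O)c1cccc(OCC=C)c1)C(C)=C
F2 | step 9 | methyl 4-(3-methylbut-2-en-1-yl)-3,5-dioxohexanoate | COC(=O)CC(=O)C(CC=C(C)C)C(C)=O
F3 | step 9 | methyl 2-[(2R)-5-methyl-2-(prop-1-en-2-yl)hex-5-en-1-yl]-4-(3-methylbut-2-en-1-yl)-3,5-dioxohexanoate | C=C(C)CC[C@H](CC(C(=O)OC)C(=O)C(CC=C(C)C)C(C)=O)C(C)=C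
F4 | step 6 | (3R)-6-methyl-3-(prop-1-en-2-yl)hept-6-enoyl chloride | C=C(C)CC[C@H](CC(=O)Cl)C(C)=C
F5 | step 6 | (4R)-1-diazo-7-methyl-4-(prop-1-en-2-yl)oct-7-en-2-one | C=C(C)CC[C@H](CC(=O)C=[N+]=[N-])C(C)=C
F6 | step 6 | (4R)-N-methoxy-N,7-dimethyl-4-(prop-1-en-2-yl)oct-7-enamide | C=C(C)CC[C@H](CCC(=O)N(C)OC)C(C)=C
F7 | step 6 | 7-methyl-1-[3-(prop-2-en-1-yloxy)phenyl]oct-6-ene-1,3-dione | C=CCOc1cccc(c1)C(=O)CC(=O)CCC=C(C)C
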